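The plan cuts the C2–C3 bond of the dihydrofuran ring. In the target a benzylic carbinol carbon (C3) sits next to a carbon (C2) bonded to the ring oxygen O1 and to an isopropenyl group: the pattern left when an α-oxy benzyl anion attacks the oxygen-bearing end of an allylic enol ether and expels the allylic oxygen. The precursor is thus an eight-membered (Z)-aryl enol ether, a 3-methyl-4H,6H-1,5-benzodioxocine, with the acetyl group hidden as a 1-ethoxyvinyl ether and the phenol as a tetrahydropyranyl acetal. One enantioselective deprotonation then contracts the ring by a transannular [2,3]-Wittig shift, forming C2–C3, closing the five-membered ring and setting both stereocentres cis.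

Key step: step 6

Remark: the amide enantiomer is chosen to lead to the (2S,3S) product.
Remark: the phenol is carried as a tetrahydropyranyl (THP) acetal and the ester is installed before any acid is used, so that the last step needs only about pH 2; the acetal carbon is stereogenic and both configurations are carried (compounds 2, 4, 5, 7–11, 19, 20) until it is lost in step 11.
Remark: a conjugate base that is only protonated on work-up (alkoxide, phenoxide, carboxylate) is counted as the neutral compound.

Step 1
Reactants: 1 5-bromo-2,4-dihydroxybenzaldehyde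
Product: 2 5-bromo-2-hydroxy-4-(tetrahydro-2H-pyran-2-yloxy)benzaldehyde
Conditions: 3,4-dihydro-2H-pyran (1.5 equiv), PPTS (0.1 equiv), CH2Cl2/THF, rt
Reagents that add atoms: 3,4-dihydro-2H-pyran, C1=COCCC1
Why: Acid-catalysed tetrahydropyranylation should occur only at the C4 hydroxyl, because the C2 hydroxyl is held in a hydrogen bond to the aldehyde; this acetaldehyde-type acetal is chosen over an alkoxymethyl ether because it later falls at the same mild acidity as the enol ether (step 11), and its new stereocentre is immaterial.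

Step 2
Reactants: 2 5-bromo-2-hydroxy-4-(tetrahydro-2H-pyran-2-yloxy)benzaldehyde; 3 tributyl(1-ethoxyvinyl)stannane
Product: 4 5-(1-ethoxyvinyl)-2-hydroxy-4-(tetrahydro-2H-pyran-2-yloxy)benzaldehyde
Conditions: Pd(PPh3)4 (5 mol %), toluene, 100 °C; chromatography on Et3N-treated silica
Reagents that add atoms: none
Why: Stille coupling of the aryl bromide with the α-alkoxyvinyl stannane runs under neutral conditions that tolerate the free phenol, the aldehyde and the acetal, and the product is kept as the enol ether, a base-stable mask of the acetyl group.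

Step 3
Reactants: 4 5-(1-ethoxyvinyl)-2-hydroxy-4-(tetrahydro-2H-pyran-2-yloxy)benzaldehyde
Product: 5 4-(1-ethoxyvinyl)-2-(hydroxymethyl)-5-(tetrahydro-2H-pyran-2-yloxy)phenol
Conditions: NaBH4, THF/EtOH, 0 °C; then H2O
Reagents that add atoms: none
Why: Borohydride reduction of the aldehyde to the salicyl alcohol proceeds under basic conditions that leave the enol ether and the acetal intact, and no stereocentre is formed.

Step 4
Reactants: 5 4-(1-ethoxyvinyl)-2-(hydroxymethyl)-5-(tetrahydro-2H-pyran-2-yloxy)phenol; 6 3-chloro-2-(chloromethyl)prop-1-ene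
Product: 8 8-(1-ethoxyvinyl)-3-methylidene-9-(tetrahydro-2H-pyran-2-yloxy)-3,4-dihydro-2H,6H-1,5-benzodioxocine, via phenol-alkylated allylic chloride 7 (not isolated)
Conditions: NaH (1.05 equiv), DMF, 0 °C, slow addition to 6 (1.2 equiv); then NaH (1.3 equiv), Bu4NI (cat.), DMF (0.01 M), rt
Reagents that add atoms: none
Why: Double Williamson etherification, in which the more acidic phenol is alkylated first and the benzylic alkoxide then closes the eight-membered ring by intramolecular SN2 displacement of a reactive allylic chloride under high dilution, the ortho-disubstituted arene and the sp2 ring carbon lowering the entropic and transannular cost.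

Step 5
Reactants: 8 8-(1-ethoxyvinyl)-3-methylidene-9-(tetrahydro-2H-pyran-2-yloxy)-3,4-dihydro-2H,6H-1,5-benzodioxocine
Product: 9 (Z)-8-(1-ethoxyvinyl)-3-methyl-9-(tetrahydro-2H-pyran-2-yloxy)-4H,6H-1,5-benzodioxocine
Conditions: KOt-Bu (0.3 equiv), DMSO, rt
Reagents that add atoms: none
Why: Base-catalysed allyl-to-propenyl ether isomerisation, in which the ArO–CH2 protons are the most acidic allylic protons, so the double bond should move kinetically towards O1 to give the aryl enol ether, whose Z geometry the ring enforces and which has no comparably acidic proton left for further migration.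

Step 6
Reactants: 9 (Z)-8-(1-ethoxyvinyl)-3-methyl-9-(tetrahydro-2H-pyran-2-yloxy)-4H,6H-1,5-benzodioxocine
Product: 11 (2S,3S)-5-(1-ethoxyvinyl)-2-(prop-1-en-2-yl)-6-(tetrahydro-2H-pyran-2-yloxy)-2,3-dihydro-1-benzofuran-3-ol, via benzylic organolithium 10 (not isolated)
Conditions: C2-symmetric [PhCH(Me)]2NH (2.6 equiv, the enantiomer that gives (2S,3S)-11), n-BuLi (2.5 equiv), THF, −78 °C; then 9, −78 → −40 °C; then H2O
Reagents that add atoms: none
Why: Proposed new method: the chiral amide removes one of the two enantiotopic hydrogens of the benzylic C6H2 group (α to O5), and the α-oxy benzyllithium 10 bonds through C6 to the oxygen-bearing enol-ether carbon C2 across the ring while the allylic O5–C4 bond is lost and the double bond moves to C3=C4, a concerted six-electron five-centre ([2,3]-Wittig) shift that contracts the eight-membered ring and leaves the C3 lithium alkoxide and the isopropenyl group. The closest known reactions are [2,3]-Wittig ring contractions of macrocyclic allylic ethers, also in enantioselective form with chiral lithium amides, and [2,3]-Wittig shifts of open-chain allyl benzyl ethers; a medium ring and an enol-ether terminus are new. The furan ring closes in a transannular 5-exo-trig mode, C6 attacking C2 with the C2=C3 π bond exocyclic to the new ring. The configuration at C3 (former C6) is set by the reagent, which decides which hydrogen leaves and so which face of the carbanion bonds, and that at C2 by the substrate: the five-centre array C6–O5–C4–C3–C2 and the nascent furan ring are fused along the forming bond like a bicyclo[3.3.0]octane, which is accessible only when cis-fused, so the two hydrogens on the new bond lie on one face and the C3 oxygen and the C2 isopropenyl group on the other. The step needs site selectivity for C6–H over the allylic C4–H and a [2,3] instead of a [1,2] shift; benzylic delocalisation favours C6, whereas an anion at C4 would be an allyl anion carrying oxygen at both ends (O5 and O1), and the Z ring alkene holds C2 directly across the ring from C6. The enol ether and the acetal offer the base no other acidic site.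

Step 7
Reactants: 12 methyl but-2-ynoate
Product: 14 methyl (2Z)-2-(hydroxymethyl)but-2-enoate, via alpha-alumino enoate 13 (not isolated)
Conditions: i-Bu2AlH (1.1 equiv), HMPA, THF, 0 °C; then CH2O (gas, from paraformaldehyde), 0 °C → rt; cold aq. HCl
Reagents that add atoms: formaldehyde, C=O
Why: Vinylalumination, in which conjugate hydroalumination of the ynoate by the i-Bu2AlH–HMPA complex gives the α-alumino enoate 13 (an aluminium allenoate) that adds to formaldehyde on the side of the β-hydrogen, so that CH3 and CO2Me end up cis and the double bond is Z.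

Step 8
Reactants: 14 methyl (2Z)-2-(hydroxymethyl)but-2-enoate
Product: 15 (2Z)-2-(hydroxymethyl)but-2-enoic acid
Conditions: LiOH, THF/H2O, 0 °C → rt; then aq. HCl to pH 2
Reagents that add atoms: water (as LiOH/H2O), O
Why: Saponification of the methyl ester with LiOH at low temperature, under which the trisubstituted Z-enoate is not expected to isomerise or to add hydroxide.

Step 9
Reactants: 15 (2Z)-2-(hydroxymethyl)but-2-enoic acid
Product: 17 (2Z)-2-[(acetyloxy)methyl]but-2-enoic acid, via mixed acetic anhydride 16 (not isolated)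
Conditions: Ac2O (2.5 equiv), pyridine, CH2Cl2, 0 °C → rt; then H2O/THF
Reagents that add atoms: acetic anhydride, CC(=O)OC(C)=O
Why: O-acetylation of the primary allylic alcohol with acetic anhydride and pyridine, the mixed anhydride 16 formed at the carboxyl group being cleaved by water during work-up and no strongly nucleophilic catalyst being present that could displace the allylic acetate.

Step 10
Reactants: 11 (2S,3S)-5-(1-ethoxyvinyl)-2-(prop-1-en-2-yl)-6-(tetrahydro-2H-pyran-2-yloxy)-2,3-dihydro-1-benzofuran-3-ol; 17 (2Z)-2-[(acetyloxy)methyl]but-2-enoic acid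
Product: 19 (2S,3S)-5-(1-ethoxyvinyl)-2-(prop-1-en-2-yl)-6-(tetrahydro-2H-pyran-2-yloxy)-2,3-dihydro-1-benzofuran-3-yl (2Z)-2-[(acetyloxy)methyl]but-2-enoate, via Yamaguchi mixed anhydride 18 (not isolated)
Conditions: 17 (1.5 equiv), 2,4,6-Cl3C6H2COCl, Et3N, toluene, rt; filtration; then 11, toluene, 70 °C
Reagents that add atoms: none
Why: Yamaguchi esterification, in which the C3 hydroxyl attacks the unhindered enoyl carbonyl of mixed anhydride 18 so that the C3–O bond and its configuration are retained, the base-buffered DMAP-free conditions sparing the enol ether, the acetal, the Z double bond and the allylic acetate, and acylation before any acid keeping the phenol masked and the benzylic alcohol away from acid.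

Step 11
Reactants: 19 (2S,3S)-5-(1-ethoxyvinyl)-2-(prop-1-en-2-yl)-6-(tetrahydro-2H-pyran-2-yloxy)-2,3-dihydro-1-benzofuran-3-yl (2Z)-2-[(acetyloxy)methyl]but-2-enoate
Product: 21 (2S,3S)-5-acetyl-6-hydroxy-2-(prop-1-en-2-yl)-2,3-dihydro-1-benzofuran-3-yl (2Z)-2-[(acetyloxy)methyl]but-2-enoate, via acetyl tetrahydropyranyl ester 20 (not isolated)
Conditions: AcOH/THF/H2O (4:2:1), 40 °C
Reagents that add atoms: water, O
Why: Acid-catalysed hydrolysis at about pH 2, in which the 1-ethoxyvinyl group gives the acetyl group at once (20) and the aryl tetrahydropyranyl acetal, a good leaving group once the ortho carbonyl is present, follows, while the acetate, the enoate, the benzylic C3 ester and both stereocentres should be untouched at this acidity.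

Compound list
1 | 5-bromo-2,4-dihydroxybenzaldehyde | O=Cc1cc(Br)c(O)cc1O | starting material
2 | 5-bromo-2-hydroxy-4-(tetrahydro-2H-pyran-2-yloxy)benzaldehyde (racemic at the acetal carbon) | O=Cc1cc(Br)c(OC2CCCCO2)cc1O | intermediate
3 | tributyl(1-ethoxyvinyl)stannane | CCCC[Sn](CCCC)(CCCC)C(=C)OCC | starting material
4 | 5-(1-ethoxyvinyl)-2-hydroxy-4-(tetrahydro-2H-pyran-2-yloxy)benzaldehyde (racemic at the acetal carbon) | O=Cc1cc(C(=C)OCC)c(OC2CCCCO2)cc1O | intermediate
5 | 4-(1-ethoxyvinyl)-2-(hydroxymethyl)-5-(tetrahydro-2H-pyran-2-yloxy)phenol (racemic at the acetal carbon) | OCc1cc(C(=C)OCC)c(OC2CCCCO2)cc1O | intermediate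
6 | 3-chloro-2-(chloromethyl)prop-1-ene | C=C(CCl)CCl | starting material
7 | [2-{[2-(chloromethyl)prop-2-en-1-yl]oxy}-5-(1-ethoxyvinyl)-4-(tetrahydro-2H-pyran-2-yloxy)phenyl]methanol (racemic at the acetal carbon) | OCc1cc(C(=C)OCC)c(OC2CCCCO2)cc1OCC(=C)CCl | intermediate (not isolated)
8 | 8-(1-ethoxyvinyl)-3-methylidene-9-(tetrahydro-2H-pyran-2-yloxy)-3,4-dihydro-2H,6H-1,5-benzodioxocine (racemic at the acetal carbon) | C=C1COCc2cc(C(=C)OCC)c(OC3CCCCO3)cc2OC1 | intermediate
9 | (Z)-8-(1-ethoxyvinyl)-3-methyl-9-(tetrahydro-2H-pyran-2-yloxy)-4H,6H-1,5-benzodioxocine (racemic at the acetal carbon) | C/C1=C/Oc2cc(OC3CCCCO3)c(C(=C)OCC)cc2COC1 | intermediate (key-step precursor)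
10 | 6-lithio derivative of 9 (α-oxy benzyllithium; configuration at C6 chosen by the amide) | C/C1=C/Oc2cc(OC3CCCCO3)c(C(=C)OCC)cc2C([Li])OC1 | intermediate (not isolated)
11 | (2S,3S)-5-(1-ethoxyvinyl)-2-(prop-1-en-2-yl)-6-(tetrahydro-2H-pyran-2-yloxy)-2,3-dihydro-1-benzofuran-3-ol (cis; both configurations at the acetal carbon) | C=C(C)[C@@H]1Oc2cc(OC3CCCCO3)c(C(=C)OCC)cc2[C@@H]1O | intermediate (key-step product)
12 | methyl but-2-ynoate | CC#CC(=O)OC | starting material
13 | methyl (2E)-2-[bis(2-methylpropyl)alumanyl]but-2-enoate (CH3 and CO2Me cis) | C/C=C(/[Al](CC(C)C)CC(C)C)C(=O)OC | intermediate (not isolated)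
14 | methyl (2Z)-2-(hydroxymethyl)but-2-enoate | C/C=C(/CO)C(=O)OC | intermediate
15 | (2Z)-2-(hydroxymethyl)but-2-enoic acid | C/C=C(/CO)C(=O)O | intermediate
16 | acetic (2Z)-2-[(acetyloxy)methyl]but-2-enoic anhydride | C/C=C(/COC(C)=O)C(=O)OC(C)=O | intermediate (not isolated)
17 | (2Z)-2-[(acetyloxy)methyl]but-2-enoic acid | C/C=C(/COC(C)=O)C(=O)O | intermediate
18 | (2Z)-2-[(acetyloxy)methyl]but-2-enoic 2,4,6-trichlorobenzoic anhydride | C/C=C(/COC(C)=O)C(=O)OC(=O)c1c(Cl)cc(Cl)cc1Cl | intermediate (not isolated)
19 | (2S,3S)-5-(1-ethoxyvinyl)-2-(prop-1-en-2-yl)-6-(tetrahydro-2H-pyran-2-yloxy)-2,3-dihydro-1-benzofuran-3-yl (2Z)-2-[(acetyloxy)methyl]but-2-enoate (both configurations at the acetal carbon) | C=C(C)[C@@H]1Oc2cc(OC3CCCCO3)c(C(=C)OCC)cc2[C@@H]1OC(=O)/C(=C\C)COC(C)=O | intermediate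
20 | (2S,3S)-5-acetyl-2-(prop-1-en-2-yl)-6-(tetrahydro-2H-pyran-2-yloxy)-2,3-dihydro-1-benzofuran-3-yl (2Z)-2-[(acetyloxy)methyl]but-2-enoate (both configurations at the acetal carbon) | C=C(C)[C@@H]1Oc2cc(OC3CCCCO3)c(C(C)=O)cc2[C@@H]1OC(=O)/C(=C\C)COC(C)=O | intermediate (not isolated)
21 | (2S,3S)-5-acetyl-6-hydroxy-2-(prop-1-en-2-yl)-2,3-dihydro-1-benzofuran-3-yl (2Z)-2-[(acetyloxy)methyl]but-2-enoate (CNP0193314.1) | C=C(C)[C@@H]1Oc2cc(O)c(C(C)=O)cc2[C@@H]1OC(=O)/C(=C\C)COC(C)=O | target

Total step count: 11.
Longest linear sequence: 8 steps (steps 1–6, 10 and 11); steps 7–9 make the side-chain acid.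

Steps most likely to fail

1. Step 6 (proposed new method). What may go wrong: metalation of the electron-rich benzylic position by the hindered amide may be too slow or may lose out to metalation at the allylic OCH2 group, and discrimination of the enantiotopic hydrogens may be poor. The fallback uses known reactions, sets out from 4 and rejoins the route at 19. Aldehyde 4 would be treated in THF at −40 °C with KOt-Bu (2.2 equiv) and the sulfonium salt 1-(2-methylprop-2-en-1-yl)thiolan-1-ium bromide F1, made from tetrahydrothiophene and 3-bromo-2-methylprop-1-ene. Corey–Chaykovsky epoxidation should give the trans vinyl epoxide 4-(1-ethoxyvinyl)-2-[trans-3-(prop-1-en-2-yl)oxiran-2-yl]-5-(tetrahydro-2H-pyran-2-yloxy)phenol F2 as its phenoxide. This should open in the same flask by 5-exo attack at the allylic carbon with inversion, to the racemic trans alcohol (2S*,3R*)-5-(1-ethoxyvinyl)-2-(prop-1-en-2-yl)-6-(tetrahydro-2H-pyran-2-yloxy)-2,3-dihydro-1-benzofuran-3-ol F3. Kinetic resolution by lipase-catalysed acylation (Candida antarctica lipase B, vinyl acetate, t-BuOMe) is expected, from the usual size rule for secondary benzylic alcohols, to convert the (3S) enantiomer into the (2R,3S) acetate F5 and to leave the (2S,3R) alcohol F4. Mitsunobu esterification of F4 with acid 17 (PPh3 and DIAD premixed, toluene, −20 °C) would invert C3 and give 19.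

2. Step 4. What may go wrong: intermolecular etherification (chain growth) may outrun closure of the eight-membered ring. The fallback sets out from 5 and rejoins at 9, so it also bypasses step 5; the ring is closed by enol-ether ring-closing metathesis instead of SN2 displacement. Copper-mediated O-vinylation of 5 (2,4,6-trivinylcyclotriboroxane–pyridine complex, Cu(OAc)2, pyridine, CH2Cl2, air, rt), selective for the phenol over the benzylic alcohol, should give [2-(ethenyloxy)-5-(1-ethoxyvinyl)-4-(tetrahydro-2H-pyran-2-yloxy)phenyl]methanol F6. O-Alkylation of the benzylic alcohol (NaH, 3-chloro-2-methylprop-1-ene, DMF) should give the diene 1-(ethenyloxy)-4-(1-ethoxyvinyl)-2-{[(2-methylprop-2-en-1-yl)oxy]methyl}-5-(tetrahydro-2H-pyran-2-yloxy)benzene F7. Ring-closing metathesis with Mo(=CHCMe2Ph)(=N-2,6-i-Pr2C6H3)[OCMe(CF3)2]2 in benzene under dilution would join the vinyl ether and the 1,1-disubstituted alkene with loss of ethene and give 9, the ring again enforcing the Z geometry.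

3. Step 10. What may go wrong: acylation of the hindered C3 hydroxyl may be slow enough for the activated acid to isomerise from Z to E or to lose its allylic acetate by SN2′ substitution. The fallback sets out from 11 and rejoins at 19; the side chain is built on the scaffold from a robust acyl group. Steglich esterification of 11 with but-2-ynoic acid (DCC, DMAP cat., CH2Cl2, 0 °C) should give the (2S,3S) but-2-ynoate F8. Hydroalumination with i-Bu2AlH/HMPA as in step 7 should give the α-alumino enoate F9, and capture with formaldehyde followed by a non-acidic tartrate work-up the (2S,3S) (2Z)-2-(hydroxymethyl)but-2-enoate F10. Acetylation (Ac2O, pyridine) then gives 19.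

Further compounds
F1 | step 6 | 1-(2-methylprop-2-en-1-yl)thiolan-1-ium bromide | C=C(C)C[S+]1CCCC1.[Br-]
F2 | step 6 | 4-(1-ethoxyvinyl)-2-[trans-3-(prop-1-en-2-yl)oxiran-2-yl]-5-(tetrahydro-2H-pyran-2-yloxy)phenol (racemic, one enantiomer drawn) | C=C(C)[C@H]1O[C@@H]1c1cc(C(=C)OCC)c(OC2CCCCO2)cc1O
F3 | step 6 | (2S*,3R*)-5-(1-ethoxyvinyl)-2-(prop-1-en-2-yl)-6-(tetrahydro-2H-pyran-2-yloxy)-2,3-dihydro-1-benzofuran-3-ol (racemic trans, one enantiomer drawn) | C=C(C)[C@@H]1Oc2cc(OC3CCCCO3)c(C(=C)OCC)cc2[C@H]1O
F4 | step 6 | (2S,3R)-5-(1-ethoxyvinyl)-2-(prop-1-en-2-yl)-6-(tetrahydro-2H-pyran-2-yloxy)-2,3-dihydro-1-benzofuran-3-ol (single enantiomer) | C=C(C)[C@@H]1Oc2cc(OC3CCCCO3)c(C(=C)OCC)cc2[C@H]1O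
F5 | step 6 | (2R,3S)-5-(1-ethoxyvinyl)-2-(prop-1-en-2-yl)-6-(tetrahydro-2H-pyran-2-yloxy)-2,3-dihydro-1-benzofuran-3-yl acetate | C=C(C)[C@H]1Oc2cc(OC3CCCCO3)c(C(=C)OCC)cc2[C@@H]1OC(C)=O
F6 | step 4 | [2-(ethenyloxy)-5-(1-ethoxyvinyl)-4-(tetrahydro-2H-pyran-2-yloxy)phenyl]methanol | OCc1cc(C(=C)OCC)c(OC2CCCCO2)cc1OC=C
F7 | step 4 | 1-(ethenyloxy)-4-(1-ethoxyvinyl)-2-{[(2-methylprop-2-en-1-yl)oxy]methyl}-5-(tetrahydro-2H-pyran-2-yloxy)benzene | C=COc1cc(OC2CCCCO2)c(C(=C)OCC)cc1COCC(C)=C
F8 | step 10 | (2S,3S)-5-(1-ethoxyvinyl)-2-(prop-1-en-2-yl)-6-(tetrahydro-2H-pyran-2-yloxy)-2,3-dihydro-1-benzofuran-3-yl but-2-ynoate | C=C(C)[C@@H]1Oc2cc(OC3CCCCO3)c(C(=C)OCC)cc2[C@@H]1OC(=O)C#CC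
F9 | step 10 | (2S,3S)-5-(1-ethoxyvinyl)-2-(prop-1-en-2-yl)-6-(tetrahydro-2H-pyran-2-yloxy)-2,3-dihydro-1-benzofuran-3-yl (2E)-2-[bis(2-methylpropyl)alumanyl]but-2-enoate | C=C(C)[C@@H]1Oc2cc(OC3CCCCO3)c(C(=C)OCC)cc2[C@@H]1OC(=O)/C(=C\C)[Al](CC(C)C)CC(C)C
F10 | step 10 | (2S,3S)-5-(1-ethoxyvinyl)-2-(prop-1-en-2-yl)-6-(tetrahydro-2H-pyran-2-yloxy)-2,3-dihydro-1-benzofuran-3-yl (2Z)-2-(hydroxymethyl)but-2-enoate | C=C(C)[C@@H]1Oc2cc(OC3CCCCO3)c(C(=C)OCC)cc2[C@@H]1OC(=O)/C(=C\C)CO
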